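## Structural features

Lespeflorin B1 is a 5-deoxy dihydroflavonol: ring A is fused to the dihydropyranone ring C through C4a–C8a, and ring B is attached at C2 through the C2–C1' bond. Ring C holds the only two stereocentres, C2 (aryl) and C3 (hydroxyl); they are adjacent, both R, and trans. Ring A carries a free hydroxyl on C7 and a prenyl group on C6, ring B a hydroxyl on C4' and a prenyl group on C3', and C5 and C8 are unsubstituted. The β-aryloxy ketone of ring C opens reversibly to a chalcone under base or heat and then loses the C2 configuration, and the α-ketol is epimerised or oxidised to the flavonol by base and air. The two ortho-prenylphenols cyclise to 2,2-dimethylchromans in acid and are epoxidised by electrophilic oxidants. The real difficulty is regiochemical: with no C5 hydroxyl, nothing steers a five-carbon unit to C6, and delivery from the C7 oxygen normally goes to C8. The key step uses the fact that each prenyl group (on C6 and on C3') stands ortho to a phenolic oxygen (on C7 and on C4'), the retron of an aromatic Claisen shift of a 1,1-dimethylallyl aryl ether, and it settles C6 against C8 with a removable bromine on C8.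

## Logic of the disconnections

**20 ⇒ 19.** Only C8–H is changed back to C8–Br. The halogen is accepted as a temporary substituent because it turns the ring A regiochemistry into a non-issue one step earlier. The forward step must remove one aryl bromide beside two free phenols, an α-ketol and two trisubstituted alkenes. This calls for a homogeneous palladium/formate reduction and rules out hydrogenation over a heterogeneous catalyst.

**19 ⇒ 18.** The C6–CH2 and C3'–CH2 bonds are cut, and each five-carbon unit is reattached through its tertiary carbon to the neighbouring phenolic oxygen. Two aryl C–C bonds become two C–O bonds that plain phenol etherification can make. The electron-rich prenyl alkenes become monosubstituted vinyl groups that tolerate an electrophilic oxidant. The forward step must be a twofold [3,3] shift below the temperature at which ring C opens, and on ring A it must go to C6 only, which the C8 bromine enforces.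

**18 ⇒ 16 ⇒ 15 (through 17).** The C3–O bond is cut. This removes one stereocentre, whose configuration follows from C2 by substrate control. The structures 18 and 19 are (2R,3R) and map atom for atom onto 20. In 15 and 16 the same spatial arrangement at C2 carries the descriptor S, because C3 has no oxygen yet. The forward steps need enolisation without retro-oxa-Michael opening, and an oxidant that takes the enol ether and leaves two vinyl groups alone.

**15 ⇒ 8 + 14.** The C2–C1' bond is cut. The route becomes convergent, each half carries one ether, and the single stereocentre is set by a catalyst. The forward step needs a catalyst that tolerates an aryl bromide and two terminal alkenes, and a base mild enough to leave the product ring closed.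

**8 ⇒ 7 ⇒ 5 (through 6).** The vinyl group is traced back to an ethynyl group, and then O1–C2 and C2–C3 are cut to release a one-carbon unit. The alkyne is chosen for this stretch because a tertiary propargyl aryl ether survives the heat and acid of ring C construction, which a tertiary allyl aryl ether would not. The semihydrogenation must stop at the alkene and spare the C–Br bond and the pyranone double bond.

**5 ⇒ 2 + 4; 2 ⇒ 1.** The tertiary C–O bond is cut, then the aryl–acyl bond. In 1 the bromine already sits between the two oxygens, and the two open positions ortho/para to them are equivalent, so acylation has one outcome. The etherification must take the non-chelated hydroxyl only.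

**14 ⇒ 11 ⇒ 10 ⇒ 9 + 4 (through 12 and 13).** The C–B bond comes from a C–Br bond, the vinyl group from an ethynyl group, and the tertiary C–O bond is cut as on ring A. The forward steps need halogen–lithium exchange at low temperature and a near-neutral hydrolysis, because the tertiary allyl ether is acid-labile.

**4 ⇒ 3.** The ester C–O bond of the activated propargyl donor is cut. Both etherifications draw on the same donor, so it is made once from the commercial alcohol and shared between the two branches. The forward step must acylate a tertiary propargylic alcohol without ionising it, which calls for a cold, base-buffered acylation and for using the ester as its solution.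

## Other disconnections considered

**Alternative 1:** The cut is the aryl ether bond O1–C8a. In the forward direction the open-chain bromoarene diol A2 would be treated with lithium 2,2,6,6-tetramethylpiperidide. Removal of the only hydrogen ortho to bromine (on C8a) and loss of bromide would give the C8–C8a aryne. The C2 alkoxide would add at C8a in a six-membered closure to give the chromanol A1. The C7 methoxymethoxy group polarises the aryne so that attack at the distal carbon C8a is also the electronically preferred one.

- In its favour: ring closure and removal of the halogen happen in one operation, where the chosen plan spends a separate step; on this point the alternative is better. Ring C is closed from an alkoxide and not next to an enolisable ketone, so C2 cannot be lost by ring opening at that stage; this is also a point for the alternative.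
- Against it here: A2 needs two carbinol stereocentres set in an acyclic array by independent asymmetric chemistry. A1 must still be oxidised at C4 and freed from three methoxymethyl ethers, and the acid for that is what cyclises ortho-prenylphenols to chromans. A strong amide base also meets a benzylic alkoxide and two allylic–benzylic CH2 groups, and the amide can capture the aryne intermolecularly.
- Comparison: the C6 prenyl problem is not solved but moved into the synthesis of the ring A building block. Both plans use a C8 bromine; the chosen plan uses it as a blocking group and never needs acid once the prenyl groups exist. The step count of the alternative is expected to be higher (stereodefined triol, protection, oxidation, deprotection).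

**Alternative 2:** The cuts are C4a–C5 and C8–C8a, so ring A is built last. The enantiopure brominated dihydropyranone A4 would act as dienophile towards the silyloxy diene A5. The CH2 terminus of A5 would bond to the enol-ether carbon (future C8a) and the methoxy-bearing terminus to the brominated carbon (future C4a). Loss of HBr, methanol and the silyl group would give the phenol A3.

- In its favour: the ring A pattern (prenyl on C6, oxygen on C7, hydrogen on C5 and C8) is written into the diene, so no blocking group and no regiochemical decision are needed; on this point the alternative is better. It is the equal of the chosen plan in convergence and in setting both stereocentres on a six-membered ring before the sensitive phenols exist.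
- Against it here: the dienophile is a vinylogous ester, a reluctant 2π partner even with the α-bromine. A5 is a trisubstituted, hydrolytically labile diene whose reactive s-cis conformer is disfavoured by the substituent on its central carbon. The forcing conditions this pair is likely to need act on a product that, once aromatised, is a β-aryloxy ketone able to open and lose C2.
- Comparison: A4 needs its own asymmetric ring construction, a C3 oxygenation and a bromination, so the step count is not lower, and acid deprotection next to ortho-prenylphenols returns. The chosen plan rests on unimolecular sigmatropic shifts driven by rearomatisation; the alternative rests on an intermolecular cycloaddition of a hindered pair.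

**Alternative 3:** The cut is C3–C4. The dialdehyde A7 would meet a chiral triazolylidene carbene. The carbene would add to the ring A aldehyde, and the resulting acyl anion equivalent would attack the pendant aldehyde. Because the α-aryl-α-aryloxy aldehyde centre epimerises quickly, one enantiomer could be funnelled to the trans ketol A6.

- In its favour: ring C and both stereocentres arise in one catalytic, redox-neutral step, where the chosen plan uses two (steps 9 and 11); in stereochemical economy the alternative is better. No oxidant is used, so the prenyl groups could be present from the start, and no halogen has to be removed afterwards.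
- Against it here: the aliphatic aldehyde is the more electrophilic one and carries an α-aryloxy leaving group. Carbene addition there would expel the phenoxide and form an acyl azolium, which destroys the substrate. Closures of this type are established onto ketones, and an aldehyde–aldehyde version with dynamic resolution has no close precedent. A7 is prone to enolisation and air oxidation.
- Comparison: the C6 prenyl group must still be placed regioselectively on the ring A salicylaldehyde, so the central problem is exported. The methoxymethyl ethers again need acid at the end. The step count is comparable on paper, but the key step is of lower confidence than a sigmatropic rearrangement.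

Key step: step 12

Assumption: the catalyst formed from [Rh(C2H4)2Cl]2 and the chiral diene is taken to deliver the aryl group to the chromone with the same facial sense as to 2-cyclohexenone, so the (S,S)-ligand is written; if the sense is the opposite, the (R,R)-ligand is used and nothing else changes.

## Route

Step 1
Reactants: 1 2-bromoresorcinol (2-bromobenzene-1,3-diol)
Product: 2 1-(3-bromo-2,4-dihydroxyphenyl)ethanone
Conditions: AcOH, BF3·OEt2, 90 °C
Reagents that add atoms: acetic acid, CC(=O)O
Why: Friedel–Crafts C-acylation of a resorcinol (Nencki-type); the two positions ortho/para to the hydroxyls are equivalent, so one ketone forms, and its boron chelate is deactivated towards a second acylation.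

Step 2
Reactants: 3 2-methylbut-3-yn-2-ol
Product: 4 2-methylbut-3-yn-2-yl trifluoroacetate
Conditions: (CF3CO)2O, DBU, MeCN, −5 °C; one batch, kept cold and used as the MeCN solution in steps 3 and 6
Reagents that add atoms: trifluoroacetic anhydride, O=C(OC(=O)C(F)(F)F)C(F)(F)F
Why: O-acylation of the tertiary propargylic alcohol by the anhydride with DBU as acid scavenger; the electron-poor ester is the leaving group needed for the copper-catalysed etherifications. The volatile, moisture-sensitive ester is not concentrated, and the single batch is divided between the two etherifications, which are run side by side.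

Step 3
Reactants: 2 1-(3-bromo-2,4-dihydroxyphenyl)ethanone; 4 2-methylbut-3-yn-2-yl trifluoroacetate
Product: 5 1-[3-bromo-2-hydroxy-4-(2-methylbut-3-yn-2-yloxy)phenyl]ethanone
Conditions: DBU, CuCl2·2H2O (cat.), MeCN, −5 to 0 °C
Reagents that add atoms: none
Why: Copper-catalysed propargylic etherification of a phenol through a copper acetylide/allenylidene; the C4 hydroxyl (para to the acetyl group, not hydrogen-bonded) is the more acidic and reacts, while the chelated C2 hydroxyl stays free.

Step 4
Reactants: 5 1-[3-bromo-2-hydroxy-4-(2-methylbut-3-yn-2-yloxy)phenyl]ethanone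
Product: 7 8-bromo-7-(2-methylbut-3-yn-2-yloxy)-4H-chromen-4-one, via dimethylamino enone 6 (not isolated)
Conditions: Me2NCH(OMe)2, toluene, 80 °C; then 1 M HCl, CH2Cl2, 23 °C
Reagents that add atoms: N,N-dimethylformamide dimethyl acetal, COC(OC)N(C)C
Why: Enaminone formation at the methyl ketone, then acid-induced cyclisation by oxa-Michael addition of the phenol and loss of dimethylamine, the standard chromone synthesis; the tertiary propargyl ether resists dilute acid and 80 °C, which is why the alkyne is carried through this step.

Step 5
Reactants: 7 8-bromo-7-(2-methylbut-3-yn-2-yloxy)-4H-chromen-4-one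
Product: 8 8-bromo-7-(2-methylbut-3-en-2-yloxy)-4H-chromen-4-one
Conditions: H2 (1 atm), Pd on CaCO3 poisoned with Pb(OAc)2, quinoline, EtOAc, 23 °C
Reagents that add atoms: none
Why: Lindlar semihydrogenation; the terminal alkyne binds the poisoned palladium much more strongly than the alkene formed, uptake is stopped at one equivalent, and the vinylogous-ester C2=C3 bond and the aryl bromide are not reduced on this catalyst.

Step 6
Reactants: 9 4-bromophenol; 4 2-methylbut-3-yn-2-yl trifluoroacetate
Product: 10 1-bromo-4-(2-methylbut-3-yn-2-yloxy)benzene
Conditions: DBU, CuCl2·2H2O (cat.), MeCN, −5 to 0 °C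
Reagents that add atoms: none
Why: The same copper-catalysed propargylic etherification as in step 3, here on a simple para-substituted phenol.

Step 7
Reactants: 10 1-bromo-4-(2-methylbut-3-yn-2-yloxy)benzene
Product: 11 1-bromo-4-(2-methylbut-3-en-2-yloxy)benzene
Conditions: H2 (1 atm), Pd on CaCO3 poisoned with Pb(OAc)2, quinoline, EtOAc, 23 °C
Reagents that add atoms: none
Why: Lindlar semihydrogenation of the terminal alkyne; the aryl bromide is inert on the poisoned catalyst.

Step 8
Reactants: 11 1-bromo-4-(2-methylbut-3-en-2-yloxy)benzene
Product: 14 [4-(2-methylbut-3-en-2-yloxy)phenyl]boronic acid, via aryllithium 12 (not isolated), via lithium aryltriisopropoxyborate 13 (not isolated)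
Conditions: n-BuLi, THF, −78 °C; B(OiPr)3, −78 to 0 °C; aq. NH4Cl
Reagents that add atoms: triisopropyl borate, CC(C)OB(OC(C)C)OC(C)C; water, O
Why: Bromine–lithium exchange and borylation of the aryllithium; the ether has no α-hydrogen and is stable to the organolithium at −78 °C, and the ammonium chloride hydrolysis keeps the acid-labile tertiary allyl ether intact.

Step 9
Reactants: 8 8-bromo-7-(2-methylbut-3-en-2-yloxy)-4H-chromen-4-one; 14 [4-(2-methylbut-3-en-2-yloxy)phenyl]boronic acid
Product: 15 (2S)-8-bromo-7-(2-methylbut-3-en-2-yloxy)-2-[4-(2-methylbut-3-en-2-yloxy)phenyl]chroman-4-one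
Conditions: [Rh(C2H4)2Cl]2 (2.5 mol%), (S,S)-2,5-diphenylbicyclo[2.2.2]octa-2,5-diene (5.5 mol%), aq. K3PO4 (0.5 equiv), toluene, 30 °C
Reagents that add atoms: none
Why: Rhodium-catalysed asymmetric 1,4-addition of an arylboronic acid to a chromone (Hayashi–Miyaura reaction); the chiral diene differentiates the enone faces as the aryl–rhodium species inserts, which sets C2, and water protonates the rhodium enolate. The substoichiometric weak base and low temperature limit retro-oxa-Michael opening of the product, and the aryl bromide and hindered vinyl groups are not touched by aryl–rhodium species.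

Step 10
Reactants: 15 (2S)-8-bromo-7-(2-methylbut-3-en-2-yloxy)-2-[4-(2-methylbut-3-en-2-yloxy)phenyl]chroman-4-one
Product: 16 (2S)-8-bromo-7-(2-methylbut-3-en-2-yloxy)-2-[4-(2-methylbut-3-en-2-yloxy)phenyl]-4-(trimethylsilyloxy)-2H-chromene
Conditions: Me3SiCl, then LiN(SiMe3)2, THF, −78 °C; pentane, filtration, used crude
Reagents that add atoms: chlorotrimethylsilane, C[Si](C)(C)Cl
Why: Kinetic enolisation with internal silyl quench; the enolate is silylated as it forms, so it has no lifetime in which to expel the C8a phenoxide, and C2 is untouched.

Step 11
Reactants: 16 (2S)-8-bromo-7-(2-methylbut-3-en-2-yloxy)-2-[4-(2-methylbut-3-en-2-yloxy)phenyl]-4-(trimethylsilyloxy)-2H-chromene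
Product: 18 (2R,3R)-8-bromo-3-hydroxy-7-(2-methylbut-3-en-2-yloxy)-2-[4-(2-methylbut-3-en-2-yloxy)phenyl]chroman-4-one, via silyloxy epoxide 17 (not isolated)
Conditions: dimethyldioxirane (1.05 equiv, acetone), CH2Cl2, −78 to −40 °C; then AcOH, THF–H2O, 0 °C
Reagents that add atoms: dimethyldioxirane, CC1(C)OO1
Why: Rubottom oxidation; the oxidant epoxidises the electron-rich enol ether on the face opposite the C2 aryl group, and hydrolytic opening at C4 gives the 2,3-trans ketol, which sets C3 by substrate control. The two monosubstituted vinyl groups are far less nucleophilic than the silyl enol ether and should survive one equivalent of oxidant at low temperature.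

Step 12
Reactants: 18 (2R,3R)-8-bromo-3-hydroxy-7-(2-methylbut-3-en-2-yloxy)-2-[4-(2-methylbut-3-en-2-yloxy)phenyl]chroman-4-one
Product: 19 (2R,3R)-8-bromo-3,7-dihydroxy-2-[4-hydroxy-3-(3-methylbut-2-enyl)phenyl]-6-(3-methylbut-2-enyl)chroman-4-one
Conditions: Eu(fod)3 (20 mol%), CHCl3, 55 °C
Reagents that add atoms: none
Why: Each tertiary allyl aryl ether undergoes a concerted aromatic Claisen rearrangement: in a chair-like six-membered transition state the vinyl CH2 terminus bonds to the ortho carbon as the O–CMe2 bond breaks, and the cyclohexadienone enolises to the phenol, which leaves the gem-dimethyl group at the alkene terminus of a linear prenyl unit. Eu(fod)3 (europium tris(6,6,7,7,8,8,8-heptafluoro-2,2-dimethyloctane-3,5-dionate)), an oxophilic trivalent europium Lewis acid, coordinates the ether oxygen and should let the shift run near 55 °C; the closest known reaction type is the Eu(fod)3-catalysed or thermal rearrangement of 1,1-dimethylallyl aryl ethers to ortho-prenylphenols, including substrates with one ortho position blocked. No ring closes and no stereocentre is formed; C2 and C3 are spectators, and the low temperature is chosen to stay below the onset of ring C opening. The selectivity needed on ring A is C6 over C8: C8 carries bromine, a shift to that carbon would give a dienone that cannot enolise and can only revert, so product formation is funnelled through C6. On ring B the two ortho positions are equivalent, so one product is expected. The free ketol can bind europium, which is why the loading is set high, and the neutral medium avoids acid-catalysed chroman formation from the new ortho-prenylphenols.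

Step 13
Reactants: 19 (2R,3R)-8-bromo-3,7-dihydroxy-2-[4-hydroxy-3-(3-methylbut-2-enyl)phenyl]-6-(3-methylbut-2-enyl)chroman-4-one
Product: 20 Lespeflorin B1, (2R,3R)-3,7-dihydroxy-2-[4-hydroxy-3-(3-methylbut-2-enyl)phenyl]-6-(3-methylbut-2-enyl)chroman-4-one
Conditions: Pd(OAc)2 (5 mol%), PPh3 (20 mol%), HCO2Na, DMF, 80 °C, argon
Reagents that add atoms: none
Why: Palladium-catalysed hydrodehalogenation by formate: zerovalent palladium inserts into the C8–Br bond, formate exchanges for bromide and loses CO2, and reductive elimination forms C8–H. Trisubstituted alkenes are not reduced under transfer conditions, and the weakly basic, oxygen-free medium is meant to spare the ketol.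

## Compound list

1 | 2-bromoresorcinol | Oc1cccc(O)c1Br | starting material
2 | 1-(3-bromo-2,4-dihydroxyphenyl)ethanone | CC(=O)c1ccc(O)c(Br)c1O | intermediate
3 | 2-methylbut-3-yn-2-ol | CC(C)(O)C#C | starting material
4 | 2-methylbut-3-yn-2-yl trifluoroacetate | C#CC(C)(C)OC(=O)C(F)(F)F | intermediate
5 | 1-[3-bromo-2-hydroxy-4-(2-methylbut-3-yn-2-yloxy)phenyl]ethanone | CC(=O)c1ccc(OC(C)(C)C#C)c(Br)c1O | intermediate
6 | (E)-1-[3-bromo-2-hydroxy-4-(2-methylbut-3-yn-2-yloxy)phenyl]-3-(dimethylamino)prop-2-en-1-one | CN(C)/C=C/C(=O)c1ccc(OC(C)(C)C#C)c(Br)c1O | intermediate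
7 | 8-bromo-7-(2-methylbut-3-yn-2-yloxy)-4H-chromen-4-one | O=c1ccoc2c(Br)c(OC(C)(C)C#C)ccc12 | intermediate
8 | 8-bromo-7-(2-methylbut-3-en-2-yloxy)-4H-chromen-4-one | O=c1ccoc2c(Br)c(OC(C)(C)C=C)ccc12 | intermediate
9 | 4-bromophenol | Oc1ccc(Br)cc1 | starting material
10 | 1-bromo-4-(2-methylbut-3-yn-2-yloxy)benzene | C#CC(C)(C)Oc1ccc(Br)cc1 | intermediate
11 | 1-bromo-4-(2-methylbut-3-en-2-yloxy)benzene | C=CC(C)(C)Oc1ccc(Br)cc1 | intermediate
12 | [4-(2-methylbut-3-en-2-yloxy)phenyl]lithium | [Li]c1ccc(OC(C)(C)C=C)cc1 | intermediate
13 | lithium triisopropoxy[4-(2-methylbut-3-en-2-yloxy)phenyl]borate | [Li+].CC(C)O[B-](OC(C)C)(OC(C)C)c1ccc(OC(C)(C)C=C)cc1 | intermediate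
14 | [4-(2-methylbut-3-en-2-yloxy)phenyl]boronic acid | OB(O)c1ccc(OC(C)(C)C=C)cc1 | intermediate
15 | (2S)-8-bromo-7-(2-methylbut-3-en-2-yloxy)-2-[4-(2-methylbut-3-en-2-yloxy)phenyl]chroman-4-one | C=CC(C)(C)Oc1ccc([C@@H]2CC(=O)c3ccc(OC(C)(C)C=C)c(Br)c3O2)cc1 | intermediate
16 | (2S)-8-bromo-7-(2-methylbut-3-en-2-yloxy)-2-[4-(2-methylbut-3-en-2-yloxy)phenyl]-4-(trimethylsilyloxy)-2H-chromene | C=CC(C)(C)Oc1ccc([C@@H]2C=C(O[Si](C)(C)C)c3ccc(OC(C)(C)C=C)c(Br)c3O2)cc1 | intermediate
17 | (2R,3R)-8-bromo-3,4-epoxy-7-(2-methylbut-3-en-2-yloxy)-2-[4-(2-methylbut-3-en-2-yloxy)phenyl]-4-(trimethylsilyloxy)chromane, epoxide oxygen trans to the C2 aryl group, C4 fixed by the cis ring fusion | C=CC(C)(C)Oc1ccc([C@H]2Oc3c(Br)c(OC(C)(C)C=C)ccc3[C@]4(O[Si](C)(C)C)O[C@H]24)cc1 | intermediate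
18 | (2R,3R)-8-bromo-3-hydroxy-7-(2-methylbut-3-en-2-yloxy)-2-[4-(2-methylbut-3-en-2-yloxy)phenyl]chroman-4-one | C=CC(C)(C)Oc1ccc([C@H]2Oc3c(Br)c(OC(C)(C)C=C)ccc3C(=O)[C@@H]2O)cc1 | intermediate
19 | (2R,3R)-8-bromo-3,7-dihydroxy-2-[4-hydroxy-3-(3-methylbut-2-enyl)phenyl]-6-(3-methylbut-2-enyl)chroman-4-one | CC(C)=CCc1cc([C@H]2Oc3c(Br)c(O)c(CC=C(C)C)cc3C(=O)[C@@H]2O)ccc1O | intermediate
20 | Lespeflorin B1, (2R,3R)-3,7-dihydroxy-2-[4-hydroxy-3-(3-methylbut-2-enyl)phenyl]-6-(3-methylbut-2-enyl)chroman-4-one | CC(C)=CCc1cc([C@H]2Oc3cc(O)c(CC=C(C)C)cc3C(=O)[C@@H]2O)ccc1O | target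

## Step count and risks

Total: 13 steps. Longest linear sequence: 9 steps (steps 1, 3, 4, 5, 9, 10, 11, 12, 13). The donor 4 is made in step 2 and feeds both branches, and the ring B branch (steps 6, 7, 8) joins at step 9.

**Step 12 (key step).** The most likely failure is incomplete or unselective rearrangement. The α-ketol can tie up the europium, and the ring B ether has no second donor to hold the catalyst. Raising the temperature to compensate invites ring C opening with loss of the C2 configuration, and ionisation of the tertiary ethers with loss of the five-carbon unit. The fallback moves the rearrangement ahead of the C3 oxygenation; it sets out from 15 and comes back at 19, replacing steps 10 to 12. Treatment of 15 with Eu(fod)3 in CHCl3 (or heating in toluene at 90 °C), where no ketol is present, should give (2S)-8-bromo-7-hydroxy-2-[4-hydroxy-3-(3-methylbut-2-enyl)phenyl]-6-(3-methylbut-2-enyl)chroman-4-one F1. Silylation of both phenols (t-BuMe2SiCl, imidazole, DMF) should give (2S)-8-bromo-7-(tert-butyldimethylsilyloxy)-2-[4-(tert-butyldimethylsilyloxy)-3-(3-methylbut-2-enyl)phenyl]-6-(3-methylbut-2-enyl)chroman-4-one F2. Enolate hydroxylation (KN(SiMe3)2, THF, −78 °C, then 3-phenyl-2-(phenylsulfonyl)oxaziridine, an oxidant that does not epoxidise the prenyl alkenes) should give (2R,3R)-8-bromo-7-(tert-butyldimethylsilyloxy)-2-[4-(tert-butyldimethylsilyloxy)-3-(3-methylbut-2-enyl)phenyl]-3-hydroxy-6-(3-methylbut-2-enyl)chroman-4-one F3. Desilylation with Bu4NF buffered by AcOH in THF at 0 °C returns to 19.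

**Step 9.** The most likely failures are slow addition to the weakly electrophilic pyranone, and erosion of enantiopurity through base-mediated reversible opening of the product ring; protodeboronation of 14 competes when the addition is slow, and the facial sense of the catalyst has to be confirmed. The fallback builds the ring by condensation and separates the enantiomers; it sets out from 5 and 11 and comes back at 15. Semihydrogenation of 5 under the conditions of step 5 should give 1-[3-bromo-2-hydroxy-4-(2-methylbut-3-en-2-yloxy)phenyl]ethanone F4. Quenching 12 (made from 11 as in step 8) with DMF should give 4-(2-methylbut-3-en-2-yloxy)benzaldehyde F5. Claisen–Schmidt condensation of F4 and F5 (KOH, EtOH) should give (E)-1-[3-bromo-2-hydroxy-4-(2-methylbut-3-en-2-yloxy)phenyl]-3-[4-(2-methylbut-3-en-2-yloxy)phenyl]prop-2-en-1-one F6. Oxa-Michael cyclisation (NaOAc, EtOH, reflux) should give racemic 8-bromo-7-(2-methylbut-3-en-2-yloxy)-2-[4-(2-methylbut-3-en-2-yloxy)phenyl]chroman-4-one F7. Preparative chromatography on a chiral stationary phase then delivers 15.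

**Step 11.** The most likely failures are competing epoxidation of the monosubstituted vinyl groups if the oxidant is in excess or the mixture warms, insufficient facial selectivity leading to the cis ketol, and premature hydrolysis of the silyl enol ether back to the ketone. The fallback is direct enolate hydroxylation, which sets out from 15 and comes back at 18, bypassing 16 and 17: KN(SiMe3)2, THF, −78 °C, then 3-phenyl-2-(phenylsulfonyl)oxaziridine, which hydroxylates enolates and leaves isolated alkenes alone. It makes no new compound (F0).

**Step 13.** The most likely failure is sluggish oxidative addition into the electron-rich C8–Br bond, which is flanked by two oxygens and further deactivated once formate deprotonates the C7 phenol. Prolonged heating in the basic medium would then erode the ketol by epimerisation at C2 or C3 and by oxidation to the flavonol. The fallback is a neutral radical-chain hydrodebromination that sets out from 19 and comes back at 20: Bu3SnH, AIBN, toluene, 80 °C. The C8 aryl radical has no alkene within reach and no favourable intramolecular hydrogen transfer, so it should simply take hydrogen from the stannane. It makes no new compound (F0).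

## Further compounds

F1 | step 12 | (2S)-8-bromo-7-hydroxy-2-[4-hydroxy-3-(3-methylbut-2-enyl)phenyl]-6-(3-methylbut-2-enyl)chroman-4-one | CC(C)=CCc1cc([C@@H]2CC(=O)c3cc(CC=C(C)C)c(O)c(Br)c3O2)ccc1O
F2 | step 12 | (2S)-8-bromo-7-(tert-butyldimethylsilyloxy)-2-[4-(tert-butyldimethylsilyloxy)-3-(3-methylbut-2-enyl)phenyl]-6-(3-methylbut-2-enyl)chroman-4-one | CC(C)=CCc1cc([C@@H]2CC(=O)c3cc(CC=C(C)C)c(O[Si](C)(C)C(C)(C)C)c(Br)c3O2)ccc1O[Si](C)(C)C(C)(C)C
F3 | step 12 | (2R,3R)-8-bromo-7-(tert-butyldimethylsilyloxy)-2-[4-(tert-butyldimethylsilyloxy)-3-(3-methylbut-2-enyl)phenyl]-3-hydroxy-6-(3-methylbut-2-enyl)chroman-4-one | CC(C)=CCc1cc([C@H]2Oc3c(Br)c(O[Si](C)(C)C(C)(C)C)c(CC=C(C)C)cc3C(=O)[C@@H]2O)ccc1O[Si](C)(C)C(C)(C)C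
F4 | step 9 | 1-[3-bromo-2-hydroxy-4-(2-methylbut-3-en-2-yloxy)phenyl]ethanone | CC(=O)c1ccc(OC(C)(C)C=C)c(Br)c1O
F5 | step 9 | 4-(2-methylbut-3-en-2-yloxy)benzaldehyde | O=Cc1ccc(OC(C)(C)C=C)cc1
F6 | step 9 | (E)-1-[3-bromo-2-hydroxy-4-(2-methylbut-3-en-2-yloxy)phenyl]-3-[4-(2-methylbut-3-en-2-yloxy)phenyl]prop-2-en-1-one | C=CC(C)(C)Oc1ccc(/C=C/C(=O)c2ccc(OC(C)(C)C=C)c(Br)c2O)cc1
F7 | step 9 | racemic 8-bromo-7-(2-methylbut-3-en-2-yloxy)-2-[4-(2-methylbut-3-en-2-yloxy)phenyl]chroman-4-one | C=CC(C)(C)Oc1ccc(C2CC(=O)c3ccc(OC(C)(C)C=C)c(Br)c3O2)cc1
F0 | step 11 | none | none
F0 | step 13 | none | none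
A1 | alternative 1 | 2,3-trans-3,7-bis(methoxymethoxy)-2-[4-(methoxymethoxy)-3-(3-methylbut-2-enyl)phenyl]-6-(3-methylbut-2-enyl)chroman-4-ol, C4 either epimer | CC(C)=CCc1cc([C@H]2Oc3cc(OCOC)c(CC=C(C)C)cc3C(O)[C@@H]2OCOC)ccc1OCOC
A2 | alternative 1 | 1-[3-bromo-4-(methoxymethoxy)-5-(3-methylbut-2-enyl)phenyl]-2-(methoxymethoxy)-3-[4-(methoxymethoxy)-3-(3-methylbut-2-enyl)phenyl]propane-1,3-diol, the two future ring C centres configured as in A1, C1 either epimer | CC(C)=CCc1cc([C@@H](O)[C@@H](OCOC)C(O)c2cc(Br)c(OCOC)c(CC=C(C)C)c2)ccc1OCOC
A3 | alternative 2 | (2R,3R)-7-hydroxy-3-(methoxymethoxy)-2-[4-(methoxymethoxy)-3-(3-methylbut-2-enyl)phenyl]-6-(3-methylbut-2-enyl)chroman-4-one | CC(C)=CCc1cc([C@H]2Oc3cc(O)c(CC=C(C)C)cc3C(=O)[C@@H]2OCOC)ccc1OCOC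
A4 | alternative 2 | (2R,3R)-5-bromo-3-(methoxymethoxy)-2-[4-(methoxymethoxy)-3-(3-methylbut-2-enyl)phenyl]-2,3-dihydro-4H-pyran-4-one | CC(C)=CCc1cc([C@H]2OC=C(Br)C(=O)[C@@H]2OCOC)ccc1OCOC
A5 | alternative 2 | tert-butyl{[(3E)-4-methoxy-3-(3-methylbut-2-enyl)buta-1,3-dien-2-yl]oxy}dimethylsilane | C=C(O[Si](C)(C)C(C)(C)C)/C(CC=C(C)C)=C/OC
A6 | alternative 3 | (2R,3R)-3-hydroxy-7-(methoxymethoxy)-2-[4-(methoxymethoxy)-3-(3-methylbut-2-enyl)phenyl]-6-(3-methylbut-2-enyl)chroman-4-one | CC(C)=CCc1cc([C@H]2Oc3cc(OCOC)c(CC=C(C)C)cc3C(=O)[C@@H]2O)ccc1OCOC
A7 | alternative 3 | 4-(methoxymethoxy)-2-{1-[4-(methoxymethoxy)-3-(3-methylbut-2-enyl)phenyl]-2-oxoethoxy}-5-(3-methylbut-2-enyl)benzaldehyde, racemic and epimerisable at the α-carbon | CC(C)=CCc1cc(C(C=O)Oc2cc(OCOC)c(CC=C(C)C)cc2C=O)ccc1OCOC
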